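The runs were computed with made-up constants; the scatter is artificial.

The product stalls: the dawn run shows 51.3% after 4.00 d and 52.6% after 10.0 d. Before charging the next flasks, you must decide whether more scavenger is worth adding.

| setting | dawn | midnight | ochre | violet |
|---|---|---|---|---|
| substrate | 0.13 M | 0.13 M | 0.13 M | 0.13 M |
| reagent | 0.65 M | 0.65 M | 0.650 M | 0.650 M |
| scavenger | 0.16 M | 0.18 M | 0.200 M | 0.290 M |
| initiator | 6.5 mM | 6.5 mM | 6.5 mM | 6.5 mM |
| remark | run made earlier | run made earlier |  |  |
| time |  |  | 10 d | 10 d |

| run | time / d | substrate / % | product / % |
|---|---|---|---|
| dawn | 0.833 | 51.2 | 41.2 |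
| dawn | 1.67 | 42.8 | 48.1 |
| dawn | 4.00 | 38.7 | 51.3 |
| dawn | 10.0 | 36.9 | 52.6 |
| midnight | 1.25 | 45.7 | 45.5 |
| midnight | 4.00 | 39.3 | 52.9 |
| midnight | 6.00 | 36.7 | 52.4 |
| midnight | 10.0 | 37.2 | 52.1 |

(readings scatter by 1 percentage point)

* part of the substrate that has reacted at the end, ochre
* part of the substrate that has reacted at the end, violet
* what raising the concentration of scavenger from its lowest to its highest value here does to the part of the substrate that has reacted (changes below 5 percentage points count as none) (no change / it falls / it rises)

Work in logarithms. Define the stall logarithm L as the natural logarithm of the substrate charged over the substrate left on the plateau (a dead-end plateau, in the field's term, if the end of the initiator stopped it); read from the mean of the final dawn and midnight substrate readings, L is 0.993.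

Now test the scavenger. If L fell in inverse proportion to it, going from 0.16 M in dawn to 0.18 M in midnight should leave 41.2% of the substrate. Midnight reads 37.2%, a gap of 4 percentage points against a scatter of 1 point per reading. So I hold L constant, and my reckoning gives 63.0% reacted in both ochre and violet, which makes the trend no change.

Charge violet as the far test, but expect no extra product from it. For the lever, I assume that the stall is the end of the initiator and that chains end in pairs; then carriers go as the root of the initiation rate, and, with the other charges held, L goes as the square root of the initiator charge. Dawn and midnight cannot test that, since both hold 6.5 mM.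

The forecast gives 62.5% for ochre, 61% for violet and the trend as no change, expecting of violet “little change, perhaps slightly lower”.

The flasks give 62.1% for ochre and 62.1% for violet, and the trend is no change. Violet's answer has moved by 5 points at 0.113 M or 0.150 M of substrate, with the other charges and the time held. Read back from ochre, L is 0.970, against 0.993 from the earlier runs.

    initiator → 2 initiating radical (k = 0.0950 h⁻¹)
    substrate + initiating radical → capped initiator + first chain carrier (k = 13000 M⁻¹ s⁻¹)
    reagent + first chain carrier ⇌ product + second chain carrier (K = 0.0270, k = 4.00 × 10⁵ M⁻¹ h⁻¹)
    substrate + second chain carrier → released group + first chain carrier (k = 6.10 × 10⁶ M⁻¹ h⁻¹)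
    2 first chain carrier → ended chains A (k = 2.10 × 10⁸ M⁻¹ s⁻¹)
    2 second chain carrier → ended chains B (k = 4.00 × 10⁶ M⁻¹ s⁻¹)
    substrate + released group ⇌ idle adduct, settled at all times (K = 3.60 M⁻¹)
    scavenger + released group → scavenged by-product (k = 84.0 M⁻¹ h⁻¹)

Take the neighbour of ochre charged with 0.0016 M of initiator. The root rule gives L = 0.493, so 38.9% should react, and the computed flask gives 38.3%.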